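**Assumption:** the target SMILES contains no stereocentres. The gem-dimethyl carbon is not stereogenic and the ring alkene is part of the chromene. The target is therefore achiral, and no stereocontrol is needed. Cathafuran C is 6-hydroxy-2-(7-hydroxy-6-prenyl-2,2-dimethyl-2H-chromen-5-yl)benzofuran.

## Retrosynthetic overview
- Disconnect the hindered C5(chromene)–C2(benzofuran) biaryl bond by Negishi coupling. The partners are a chromene-5-triflate and a 6-silyloxybenzofuran-2-ylzinc.
- The 5-OTf/7-OTBS chromene comes from the 5,7-diol by silylation of the less hindered 7-OH, then triflation of the peri 5-OH.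
- Central step: annulation of 2-prenylphloroglucinol with prenal, which differentiates the two ortho positions of the symmetric phloroglucinol core and gives the 6-prenyl-5,7-dihydroxy-2,2-dimethylchromene.
- Order of bond formation: C-prenylation of phloroglucinol, then the pyran ring, then the biaryl bond. The benzofuran is a commercial starting material, so no ring is formed after the pyran.

## Route

**Step 1**
Reactants: 1 phloroglucinol (benzene-1,3,5-triol); 2 prenyl bromide (1-bromo-3-methylbut-2-ene)
Product: 3 2-prenylphloroglucinol (2-(3-methylbut-2-enyl)benzene-1,3,5-triol)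
Conditions: 1 (3 equiv), 2 (1 equiv), KOH (1 equiv), H2O, 0 °C → rt, 4 h
Reagents that add atoms: prenyl bromide, CC(C)=CCBr
Why: all three ring CH positions of phloroglucinol are equivalent, so C-alkylation of the phenoxide (Friedel–Crafts-type) has no regiochemical problem. Excess cheap 1 limits over-prenylation, and no stereocentre is formed.

**Step 2**
Reactants: 3 2-prenylphloroglucinol; 4 prenal (3-methylbut-2-enal)
Product: 5 5,7-dihydroxy-2,2-dimethyl-6-(3-methylbut-2-enyl)-2H-chromene
Conditions: 4 (1.05 equiv), pyridine, 110 °C (sealed tube), 12 h
Reagents that add atoms: prenal, CC(C)=CC=O (loses H2O; its five carbons are retained)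
Why: this is a phenol–enal chromenylation, i.e. Knoevenagel-type ortho-alkylation via the non-aromatic keto tautomer followed by oxa-6π electrocyclization. It differentiates the two flanks of 3. Closure through the unhindered O5 is favoured over closure through the prenyl-flanked O1/O3, which would put the CMe2 group next to the prenyl and incur allylic strain. This gives the 6-prenyl isomer, which has no stereocentre.

**Step 3**
Reactants: 5 5,7-dihydroxy-6-prenyl-2,2-dimethylchromene; 6 TBSCl (tert-butyldimethylsilyl chloride)
Product: 7 7-(tert-butyldimethylsilyloxy)-5-hydroxy-6-prenyl-2,2-dimethyl-2H-chromene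
Conditions: 6 (1.0 equiv), imidazole (1.2 equiv), DMF, 0 °C, 2 h
Reagents that add atoms: TBSCl, CC(C)(C)[Si](C)(C)Cl
Why: silylation is sensitive to sterics. The 5-OH is shielded by the peri C4–H and the ortho prenyl, while the 7-OH has only the prenyl and C8–H, so the 7-OH reacts first. This is kinetic regioselective silylation, and no stereocentre is formed.

**Step 4**
Reactants: 7; 8 triflic anhydride
Product: 9 7-(tert-butyldimethylsilyloxy)-6-prenyl-2,2-dimethyl-2H-chromen-5-yl triflate
Conditions: 8 (1.2 equiv), pyridine, CH2Cl2, −10 → 0 °C, 30 min
Reagents that add atoms: Tf2O, O=S(=O)(OS(=O)(=O)C(F)(F)F)C(F)(F)F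
Why: standard phenol triflation converts the remaining 5-OH into a cross-coupling handle. Pyridine buffers TfOH, so the prenyl and chromene alkenes and the TBS ether survive.

**Step 5**
Reactants: 10 6-hydroxybenzofuran (benzofuran-6-ol, commercial); 6 TBSCl
Product: 11 6-(tert-butyldimethylsilyloxy)benzofuran
Conditions: 6 (1.1 equiv), imidazole (1.2 equiv), DMF, rt, 2 h
Reagents that add atoms: TBSCl, CC(C)(C)[Si](C)(C)Cl
Why: silylation masks the acidic phenol so that C2 lithiation can proceed cleanly in the next step. No stereocentre is involved.

**Step 6**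
Reactants: 11 6-(TBSO)benzofuran; 9 chromenyl triflate
Product: 12 bis-TBS cathafuran C
Conditions: 11 (1.5 equiv), n-BuLi (1.5 equiv), THF, −78 → −40 °C, 1 h; then ZnCl2 (1.6 equiv), 0 °C; then 9 (1 equiv), Pd-PEPPSI-IPent (5 mol%), LiCl, THF, 65 °C, 12 h
Reagents that add atoms: none (the benzofuranyl group comes from 11; n-BuLi and ZnCl2 leave no atoms in the product)
Why: this is a Negishi coupling. The C2–H of benzofuran is the most acidic site, so lithiation is C2-selective, and the resulting arylzinc couples with the di-ortho-substituted aryl triflate. A bulky NHC–Pd catalyst is used to overcome the hindrance. The step is achiral.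

**Step 7**
Reactants: 12
Product: 13 cathafuran C (target)
Conditions: TBAF (3 equiv), THF, 0 °C → rt, 1 h
Reagents that add atoms: none
Why: fluoride removes both aryl TBS ethers. The prenyl group, the chromene alkene and the benzofuran are inert, and the target is achiral.

**Check against the target SMILES.**
- The central ring carries prenyl at C6, 7-OH, H at C8, the pyran oxygen at C8a, the CH=CH–CMe2 ring at C4a, and the benzofuran at C5 (flanked by the prenyl and C4a). This matches the target.
- The benzofuran is attached through C2 and has 6-OH.
- Atom balance: 3 is C11H14O3; 3 + C5H8O (4) − H2O gives 5, C16H20O3; the final product 13 is C24H24O4, as in the target SMILES.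

## Compound list
1 | phloroglucinol | Oc1cc(O)cc(O)c1 | starting material
2 | prenyl bromide | CC(C)=CCBr | starting material
3 | 2-prenylphloroglucinol | CC(C)=CCc1c(O)cc(O)cc1O | intermediate
4 | prenal (3-methylbut-2-enal) | CC(C)=CC=O | starting material
5 | 5,7-dihydroxy-6-prenyl-2,2-dimethyl-2H-chromene | CC(C)=CCc1c(O)cc2OC(C)(C)C=Cc2c1O | intermediate
6 | TBSCl | CC(C)(C)[Si](C)(C)Cl | starting material (reagent)
7 | 7-OTBS-5-hydroxy-6-prenyl-2,2-dimethylchromene | CC(C)=CCc1c(O[Si](C)(C)C(C)(C)C)cc2OC(C)(C)C=Cc2c1O | intermediate
8 | triflic anhydride | O=S(=O)(OS(=O)(=O)C(F)(F)F)C(F)(F)F | starting material (reagent)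
9 | 7-OTBS-6-prenyl-2,2-dimethylchromen-5-yl triflate | CC(C)=CCc1c(O[Si](C)(C)C(C)(C)C)cc2OC(C)(C)C=Cc2c1OS(=O)(=O)C(F)(F)F | intermediate
10 | 6-hydroxybenzofuran | Oc1ccc2ccoc2c1 | starting material
11 | 6-(TBSO)benzofuran | CC(C)(C)[Si](C)(C)Oc1ccc2ccoc2c1 | intermediate
12 | bis-TBS cathafuran C | CC(C)=CCc1c(O[Si](C)(C)C(C)(C)C)cc2OC(C)(C)C=Cc2c1-c1cc2ccc(O[Si](C)(C)C(C)(C)C)cc2o1 | intermediate
13 | cathafuran C | CC(C)=CCc1c(O)cc2OC(C)(C)C=Cc2c1-c1cc2ccc(O)cc2o1 | target

## Totals
Total steps: 7. Longest linear sequence: 6 (1 → 3 → 5 → 7 → 9 → 12 → 13).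

## Three steps most likely to fail
1. **Step 2 (annulation regiochemistry).** Some 8-prenyl isomer from closure at O1/O3, and some bis-annulation, are likely.
   - Fallback (different approach): alkylate the unhindered O5 of 3 with 3-chloro-3-methylbut-1-yne (CuCl2/DBU). Heat the propargyl ether to drive the Claisen rearrangement and 6π closure, which fixes the 6-prenyl regiochemistry.
2. **Step 3 (7-OH versus 5-OH discrimination).** The selectivity may be poor, since both OH groups are ortho to the prenyl.
   - Fallback (different approach): avoid the differentiation altogether. Build a symmetric 2-(3,5-dihydroxyphenyl)benzofuran (moracin M type) by Sonogashira–cyclization of 4-iodoresorcinol with 3,5-dimethoxyphenylacetylene. Block C4′ as the bromide, then install the pyran ring and prenyl at C2′/C6′.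
3. **Step 6 (Negishi coupling of the di-ortho-substituted aryl triflate).** Hindrance may give protodetriflation or homocoupling.
   - Fallback (different approach): convert 9 to the terminal aryl alkyne (Pd/TMS-acetylene, then K2CO3/MeOH). Form the benzofuran de novo by Pd/Cu Sonogashira–cyclization with 2-iodo-5-silyloxyphenol, then remove the silyl groups with TBAF.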